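**Plan** (benzofuran numbering; ring A = benzene ring, ring B = dihydrofuran ring, C1' = side-chain carbon on C2)
1. Retrosynthesis: the C1'=CH2 alkene is traced back to its hydrate (C1'–OH). Then the C3–O angelate ester, the C3a–C3 bond of ring B and the O1–C2 ether are cut in that order. This leaves an iodinated hydroxy-dimethoxyacetophenone, racemic 2-isopropenyloxirane and angelic acid.
2. Forward: ring A is bought as gallacetophenone and dressed (steps 1–4). The five-carbon chain is hung on O1 (step 6), hydrated and oxidised (steps 7–8). Ring B is closed (step 9), then the ester (step 10) and the alkene (step 11) are made.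
3. Enabling feature: C3a is the only free position ortho to O1 in ring A, so iodine enters there alone. C2 is a hub for three donor arms: C3a (through O1–C7a), the C3 aldehyde oxygen and the C1' hydroxyl. Bound facially to one chromium centre, these arms let the aryl group reach C3 only on the face that puts C3–O cis to the C2 side chain.
4. Helpers: iodine on C3a is the activating group and is lost in step 9. The C1' hydroxyl anchors the temporary chelate rings and also masks the alkene, which would otherwise invite 5-exo carbometalation and conjugation of the aldehyde; it is lost in step 11.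
5. Stereochemistry: C2 comes from the chiral palladium catalyst in step 6. C3 comes from C2 through the chelate in step 9. The Z alkene is bought with angelic acid and kept by a base-poor acylation.

Key step: step 9

Assumption: the (S,S) antipode of the DACH-naphthyl diphosphine is taken to give the (R)-ether 8, by analogy with the sense known for other heteroatom nucleophiles and vinyl oxiranes. If the sense is opposite, the (R,R) ligand is used and nothing else changes.

Step 1
Reactants: 1 1-(2,3,4-trihydroxyphenyl)ethanone (gallacetophenone)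
Product: 2 1-[4-(benzyloxy)-2,3-dihydroxyphenyl]ethanone
Conditions: BnBr (1.0 equiv), NaHCO3, NaI (cat.), DMF, 40 °C
Reagents that add atoms: benzyl bromide, BrCc1ccccc1
Why: Williamson etherification with a weak base should select the 4-hydroxyl, which is para to the acetyl group and the most acidic, while the 2-hydroxyl is held in a hydrogen bond to the ketone.

Step 2
Reactants: 2 1-[4-(benzyloxy)-2,3-dihydroxyphenyl]ethanone
Product: 3 1-[4-(benzyloxy)-2,3-dimethoxyphenyl]ethanone
Conditions: MeI (excess), K2CO3, DMF, 50 °C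
Reagents that add atoms: methyl iodide, CI
Why: Williamson methylation of the two remaining phenols, in which warm DMF and excess halide overcome the hydrogen bond of the 2-hydroxyl.

Step 3
Reactants: 3 1-[4-(benzyloxy)-2,3-dimethoxyphenyl]ethanone
Product: 4 1-(4-hydroxy-2,3-dimethoxyphenyl)ethanone
Conditions: H2 (1 atm), Pd/C, EtOAc, 23 °C
Reagents that add atoms: none
Why: Hydrogenolysis of a benzyl aryl ether is much faster than reduction of the electron-rich aryl ketone under these mild conditions.

Step 4
Reactants: 4 1-(4-hydroxy-2,3-dimethoxyphenyl)ethanone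
Product: 5 1-(4-hydroxy-5-iodo-2,3-dimethoxyphenyl)ethanone
Conditions: N-iodosuccinimide, TsOH (cat.), MeCN, 0 to 23 °C
Reagents that add atoms: N-iodosuccinimide, O=C1CCC(=O)N1I
Why: Electrophilic aromatic iodination of a phenol goes ortho or para to the hydroxyl; para is blocked by acetyl and one ortho site by methoxy, so only the carbon that becomes C3a can react.

Step 5
Reactants: 6 2-methylprop-2-enal (methacrolein)
Product: 7 rac-2-(prop-1-en-2-yl)oxirane
Conditions: Me3SI, NaH, DMSO/THF, 0 °C; distilled
Reagents that add atoms: trimethylsulfonium iodide, C[S+](C)C.[I-]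
Why: Corey–Chaykovsky epoxidation, in which the unstabilised sulfonium ylide adds 1,2 to the enal and closes to the vinyl oxirane; the product may stay racemic because step 6 is stereoconvergent.

Step 6
Reactants: 5 1-(4-hydroxy-5-iodo-2,3-dimethoxyphenyl)ethanone; 7 rac-2-(prop-1-en-2-yl)oxirane
Product: 8 1-(4-{[(2R)-1-hydroxy-3-methylbut-3-en-2-yl]oxy}-5-iodo-2,3-dimethoxyphenyl)ethanone
Conditions: Pd2(dba)3·CHCl3 (1 mol %), N,N'-[(1S,2S)-cyclohexane-1,2-diyl]bis[2-(diphenylphosphino)-1-naphthamide] (3 mol %), CH2Cl2, 0 to 23 °C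
Reagents that add atoms: none
Why: Tsuji–Trost allylic etherification run as a dynamic kinetic asymmetric transformation: zerovalent palladium opens both enantiomers of 7 to π-allyl alkoxides that interconvert by π-σ-π slippage at the CH2 terminus, the alkoxide deprotonates 5 and its hydrogen bond guides the phenoxide to the neighbouring internal carbon, and the ligand pocket fixes C2 as R.

Step 7
Reactants: 8 1-(4-{[(2R)-1-hydroxy-3-methylbut-3-en-2-yl]oxy}-5-iodo-2,3-dimethoxyphenyl)ethanone
Product: 9 1-(4-{[(2S)-1,3-dihydroxy-3-methylbutan-2-yl]oxy}-5-iodo-2,3-dimethoxyphenyl)ethanone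
Conditions: Co(acac)2 (10 mol %), PhSiH3, O2 (1 atm), THF, 23 °C
Reagents that add atoms: dioxygen, O=O
Why: Mukaiyama hydration, in which hydrogen-atom transfer from a cobalt hydride to the 1,1-disubstituted alkene gives the tertiary radical, which is trapped by O2 and reduced by the silane to the Markovnikov alcohol; C2 is untouched and only its descriptor changes.

Step 8
Reactants: 9 1-(4-{[(2S)-1,3-dihydroxy-3-methylbutan-2-yl]oxy}-5-iodo-2,3-dimethoxyphenyl)ethanone
Product: 10 (2R)-2-(4-acetyl-6-iodo-2,3-dimethoxyphenoxy)-3-hydroxy-3-methylbutanal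
Conditions: TEMPO (10 mol %), PhI(OAc)2, CH2Cl2, 23 °C; used crude
Reagents that add atoms: none
Why: Oxoammonium (TEMPO) oxidation takes the primary alcohol to the aldehyde, cannot touch the tertiary alcohol and is mild enough for the epimerisable C2–H.

Step 9
Reactants: 10 (2R)-2-(4-acetyl-6-iodo-2,3-dimethoxyphenoxy)-3-hydroxy-3-methylbutanal
Product: 12 1-[(2S,3R)-3-hydroxy-2-(2-hydroxypropan-2-yl)-6,7-dimethoxy-2,3-dihydro-1-benzofuran-5-yl]ethanone, via arylchromium dichloride 11 (not isolated)
Conditions: CrCl2 (6 equiv), NiCl2 (2 mol %), THF/DMF 20:1, 0.02 M, 23 °C; aq. EDTA work-up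
Reagents that add atoms: chromium dichloride, Cl[Cr]Cl (its atoms stay only in 11)
Why: Zerovalent nickel formed in situ inserts into the C3a–I bond, the aryl group passes to trivalent chromium to give 11, and the aryl–chromium bond adds across the aldehyde C=O through a closed four-centre transition state; this is the intramolecular Nozaki–Hiyama–Kishi reaction, whose closest known relatives are closures of iodoarene aldehydes to benzo-fused cyclic carbinols. Ring B closes in the 5-exo-trig mode through the C3a–C3 bond. In such a transition state chromium must sit on the ring face towards which the new C3–O bond points, so C3 is decided by where the metal is held. In the weakly donating medium the C1' hydroxyl should bind the oxophilic metal (ligand exchange is eased by the trans-labilising aryl group and by excess divalent chromium), so that C3a, the aldehyde oxygen and the carbinol oxygen fill one face of the octahedron with C2–H turned away, and C3–O forms cis to the side chain (3R). The step needs the aldehyde to react rather than the C5 methyl ketone, which rests on the known inertness of arylchromium reagents towards ketones, and the site on ring A is fixed by the iodine. The non-basic, non-acidic medium should spare C2–H, avoid retro-aldol loss of acetone and avoid dehydration to the benzofuran, and with the alkene stored as its hydrate neither 5-exo carbonickelation nor conjugation of the aldehyde can compete.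

Step 10
Reactants: 12 1-[(2S,3R)-3-hydroxy-2-(2-hydroxypropan-2-yl)-6,7-dimethoxy-2,3-dihydro-1-benzofuran-5-yl]ethanone; 13 angelic acid, (2Z)-2-methylbut-2-enoic acid
Product: 15 (2S,3R)-5-acetyl-2-(2-hydroxypropan-2-yl)-6,7-dimethoxy-2,3-dihydro-1-benzofuran-3-yl (2Z)-2-methylbut-2-enoate, via mixed anhydride 14 (not isolated)
Conditions: 13, 2,4,6-trichlorobenzoyl chloride, Et3N, toluene, 23 °C; then 12, toluene, 70 °C (no DMAP)
Reagents that add atoms: 2,4,6-trichlorobenzoyl chloride, O=C(Cl)c1c(Cl)cc(Cl)cc1Cl (its atoms stay only in 14)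
Why: Yamaguchi-type mixed-anhydride esterification without a nucleophilic catalyst acylates only the secondary C3–OH (the tertiary C1'–OH is too hindered) and avoids Z to E drift of the angelate; the C3–O bond is not broken, so C3 is kept.

Step 11
Reactants: 15 (2S,3R)-5-acetyl-2-(2-hydroxypropan-2-yl)-6,7-dimethoxy-2,3-dihydro-1-benzofuran-3-yl (2Z)-2-methylbut-2-enoate
Product: 16 (2R,3R)-5-acetyl-6,7-dimethoxy-2-(prop-1-en-2-yl)-2,3-dihydro-1-benzofuran-3-yl (2Z)-2-methylbut-2-enoate (target)
Conditions: Ph2S[OC(CF3)2Ph]2 (1.5 equiv), CH2Cl2, 0 °C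
Reagents that add atoms: none
Why: Sulfurane dehydration of a tertiary alcohol runs through an alkoxysulfonium ion at low temperature, and the fluoroalkoxide should take one of the six methyl hydrogens rather than the hindered, oxygen-flanked C2–H, giving the isopropenyl group without acid that would ionise C3–O.

**Compound list**
1 | 1-(2,3,4-trihydroxyphenyl)ethanone | CC(=O)c1ccc(O)c(O)c1O | starting material
2 | 1-[4-(benzyloxy)-2,3-dihydroxyphenyl]ethanone | CC(=O)c1ccc(OCc2ccccc2)c(O)c1O | intermediate
3 | 1-[4-(benzyloxy)-2,3-dimethoxyphenyl]ethanone | CC(=O)c1ccc(OCc2ccccc2)c(OC)c1OC | intermediate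
4 | 1-(4-hydroxy-2,3-dimethoxyphenyl)ethanone | CC(=O)c1ccc(O)c(OC)c1OC | intermediate
5 | 1-(4-hydroxy-5-iodo-2,3-dimethoxyphenyl)ethanone | CC(=O)c1cc(I)c(O)c(OC)c1OC | intermediate
6 | 2-methylprop-2-enal | CC(=C)C=O | starting material
7 | rac-2-(prop-1-en-2-yl)oxirane | CC(=C)C1CO1 | intermediate
8 | 1-(4-{[(2R)-1-hydroxy-3-methylbut-3-en-2-yl]oxy}-5-iodo-2,3-dimethoxyphenyl)ethanone | C=C(C)[C@@H](Oc1c(I)cc(C(C)=O)c(OC)c1OC)CO | intermediate
9 | 1-(4-{[(2S)-1,3-dihydroxy-3-methylbutan-2-yl]oxy}-5-iodo-2,3-dimethoxyphenyl)ethanone | CC(C)(O)[C@@H](Oc1c(I)cc(C(C)=O)c(OC)c1OC)CO | intermediate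
10 | (2R)-2-(4-acetyl-6-iodo-2,3-dimethoxyphenoxy)-3-hydroxy-3-methylbutanal | CC(C)(O)[C@@H](Oc1c(I)cc(C(C)=O)c(OC)c1OC)C=O | intermediate
11 | arylchromium dichloride from 10 (C–I replaced by C–CrCl2, solvent ligands omitted) | CC(C)(O)[C@@H](Oc1c([Cr](Cl)Cl)cc(C(C)=O)c(OC)c1OC)C=O | intermediate
12 | 1-[(2S,3R)-3-hydroxy-2-(2-hydroxypropan-2-yl)-6,7-dimethoxy-2,3-dihydro-1-benzofuran-5-yl]ethanone (cis) | CC(C)(O)[C@H]1Oc2c(cc(C(C)=O)c(OC)c2OC)[C@H]1O | intermediate
13 | angelic acid, (2Z)-2-methylbut-2-enoic acid | C/C=C(/C)C(=O)O | starting material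
14 | (2Z)-2-methylbut-2-enoic 2,4,6-trichlorobenzoic anhydride | C/C=C(/C)C(=O)OC(=O)c1c(Cl)cc(Cl)cc1Cl | intermediate
15 | (2S,3R)-5-acetyl-2-(2-hydroxypropan-2-yl)-6,7-dimethoxy-2,3-dihydro-1-benzofuran-3-yl (2Z)-2-methylbut-2-enoate | CC(C)(O)[C@H]1Oc2c(cc(C(C)=O)c(OC)c2OC)[C@H]1OC(=O)/C(C)=C\C | intermediate
16 | (2R,3R)-5-acetyl-6,7-dimethoxy-2-(prop-1-en-2-yl)-2,3-dihydro-1-benzofuran-3-yl (2Z)-2-methylbut-2-enoate | C=C(C)[C@H]1Oc2c(cc(C(C)=O)c(OC)c2OC)[C@H]1OC(=O)/C(C)=C\C | target

Total steps: 11. Longest linear sequence: 10 (steps 1–4 and 6–11).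

**Steps most likely to fail**

Step 9. Facial selectivity would be lost or reversed if donor solvent displaces the C1' hydroxyl from chromium, because the metal would then take the face away from the bulky side chain. Protodemetalation of the aryl–chromium bond is a second possible loss.
Fallback (sets out from 10, comes back at 12): the stereocentre is set by hydride delivery instead of by the C–C bond formation. The same nickel/chromium closure is run in DMF with no facial control asked of it. It should give mainly the trans-diol 1-[(2S,3S)-3-hydroxy-2-(2-hydroxypropan-2-yl)-6,7-dimethoxy-2,3-dihydro-1-benzofuran-5-yl]ethanone F1. MnO2 in CH2Cl2 then oxidises only the benzylic carbinol to the hydroxy ketone (2R)-5-acetyl-2-(2-hydroxypropan-2-yl)-6,7-dimethoxy-1-benzofuran-3(2H)-one F2. A Narasaka–Prasad reduction (Et2BOMe, NaBH4, THF/MeOH, −78 °C) follows. The boron chelate between C1'–O and C3=O activates this ketone over the acetyl group, and external hydride enters anti to the side chain to give the cis-diol 12.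

Step 6. The product is an allylic ether of an acidic phenol and could re-ionise, which would erode regio- and enantiopurity. Oxidative addition of palladium into the C–I bond is a further risk.
Fallback (sets out from 5, comes back at 8): the ether is made by SN2 displacement on a preformed stereocentre.
- Commercial 2-[(tert-butyldimethylsilyl)oxy]-N-methoxy-N-methylacetamide and isopropenylmagnesium bromide give the enone 1-[(tert-butyldimethylsilyl)oxy]-3-methylbut-3-en-2-one F3.
- Corey–Bakshi–Shibata reduction with the (S)-methyl oxazaborolidine and BH3·SMe2 gives (2S)-1-[(tert-butyldimethylsilyl)oxy]-3-methylbut-3-en-2-ol F4.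
- Mitsunobu etherification with 5 (PPh3, DIAD, toluene, 0 °C) inverts the carbinol to the silyl ether 1-(4-{[(2R)-1-[(tert-butyldimethylsilyl)oxy]-3-methylbut-3-en-2-yl]oxy}-5-iodo-2,3-dimethoxyphenyl)ethanone F5.
- HF·pyridine in THF then frees 8.

Step 11. The cis ester could take part once C1'–O is activated, leading to acyl shift. Elimination could also go towards C2, or angelic acid could be lost with aromatisation to the benzofuran.
Fallback (sets out from 12, comes back at 16): the alkene is made before the ester is present.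
- TESCl and imidazole in DMF at 0 °C silylate only the secondary alcohol, giving 1-[(2S,3R)-2-(2-hydroxypropan-2-yl)-6,7-dimethoxy-3-[(triethylsilyl)oxy]-2,3-dihydro-1-benzofuran-5-yl]ethanone F6.
- The same sulfurane dehydration gives 1-[(2R,3R)-6,7-dimethoxy-2-(prop-1-en-2-yl)-3-[(triethylsilyl)oxy]-2,3-dihydro-1-benzofuran-5-yl]ethanone F7.
- Buffered HF·pyridine frees the cis-alcohol 1-[(2R,3R)-3-hydroxy-6,7-dimethoxy-2-(prop-1-en-2-yl)-2,3-dihydro-1-benzofuran-5-yl]ethanone F8.
- F8 is acylated with mixed anhydride 14 as in step 10 to give 16.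

**Further compounds**
F1 | step 9 | 1-[(2S,3S)-3-hydroxy-2-(2-hydroxypropan-2-yl)-6,7-dimethoxy-2,3-dihydro-1-benzofuran-5-yl]ethanone | CC(C)(O)[C@H]1Oc2c(cc(C(C)=O)c(OC)c2OC)[C@@H]1O
F2 | step 9 | (2R)-5-acetyl-2-(2-hydroxypropan-2-yl)-6,7-dimethoxy-1-benzofuran-3(2H)-one | CC(C)(O)[C@H]1Oc2c(cc(C(C)=O)c(OC)c2OC)C1=O
F3 | step 6 | 1-[(tert-butyldimethylsilyl)oxy]-3-methylbut-3-en-2-one | C=C(C)C(=O)CO[Si](C)(C)C(C)(C)C
F4 | step 6 | (2S)-1-[(tert-butyldimethylsilyl)oxy]-3-methylbut-3-en-2-ol | C=C(C)[C@H](O)CO[Si](C)(C)C(C)(C)C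
F5 | step 6 | 1-(4-{[(2R)-1-[(tert-butyldimethylsilyl)oxy]-3-methylbut-3-en-2-yl]oxy}-5-iodo-2,3-dimethoxyphenyl)ethanone | C=C(C)[C@@H](Oc1c(I)cc(C(C)=O)c(OC)c1OC)CO[Si](C)(C)C(C)(C)C
F6 | step 11 | 1-[(2S,3R)-2-(2-hydroxypropan-2-yl)-6,7-dimethoxy-3-[(triethylsilyl)oxy]-2,3-dihydro-1-benzofuran-5-yl]ethanone | CC(C)(O)[C@H]1Oc2c(cc(C(C)=O)c(OC)c2OC)[C@H]1O[Si](CC)(CC)CC
F7 | step 11 | 1-[(2R,3R)-6,7-dimethoxy-2-(prop-1-en-2-yl)-3-[(triethylsilyl)oxy]-2,3-dihydro-1-benzofuran-5-yl]ethanone | C=C(C)[C@H]1Oc2c(cc(C(C)=O)c(OC)c2OC)[C@H]1O[Si](CC)(CC)CC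
F8 | step 11 | 1-[(2R,3R)-3-hydroxy-6,7-dimethoxy-2-(prop-1-en-2-yl)-2,3-dihydro-1-benzofuran-5-yl]ethanone | C=C(C)[C@H]1Oc2c(cc(C(C)=O)c(OC)c2OC)[C@H]1O
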